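Which of the three recipes should I charge next, if the complex with two exchanged is to stand as high as possible against the trapped intermediate at the end?

the same everywhere: leaving ligand 0.0500 M; capture agent 2.00 mM; time 1.0 min
- Friday's: starting complex 0.10 M; incoming ligand 0.0900 M; everything together at the start
- Sunday's: starting complex 0.10 M (fed, over 50 s); incoming ligand 0.0900 M; all else is in the flask from the start; the feed brings no volume worth counting
- Tuesday's: starting complex 0.10 M; incoming ligand 0.0900 M (fed, over 50 s); all else is in the flask from the start; the feed brings no volume worth counting

    starting complex + incoming ligand ⇌ leaving ligand + complex with one exchanged (K1 = 34, k1 = 0.225 L mol⁻¹ s⁻¹)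
    complex with one exchanged + incoming ligand ⇌ leaving ligand + complex with two exchanged (K2 = 0.437, k2 = 0.0596 L mol⁻¹ s⁻¹)
    complex with one exchanged → decomposed reagent (k3 = 0.0710 s⁻¹)
    complex with one exchanged + capture agent → trapped intermediate (k4 = 0.725 L mol⁻¹ s⁻¹)
    complex with two exchanged → over-reaction product (k5 = 0.00982 s⁻¹)

1. the flask with the highest share of complex with two exchanged in complex with two exchanged plus trapped intermediate ("all alike" if they lie within 1.5 percentage points) (Friday's / Sunday's / Tuesday's / all alike)
2. share of complex with two exchanged in complex with two exchanged plus trapped intermediate at the end, Friday's
3. share of complex with two exchanged in complex with two exchanged plus trapped intermediate at the end, Sunday's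
4. share of complex with two exchanged in complex with two exchanged plus trapped intermediate at the end, Tuesday's

Both products are made from the complex with one exchanged, so I divided the forward rate of the second exchange by the rate of capture, and its concentration dropped out, and time with it. What remained was the constant of the second exchange times c(incoming ligand), over the capture constant times c(capture agent). At the charges this ratio is 3.70, and I carried it as S, the selectivity factor, the forward rate of the second exchange over the rate of capture. S divided by one plus S turns it into a share of what is being made, here 78.7%. I used that to rank recipes and not as an end share: in Friday's flask the complex with two exchanged also goes on to the over-reaction product, with a half-life of 1.2 min by that step alone, and the run lasts 1.0 min.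

With c(capture agent) charged alike, S follows c(incoming ligand), so the recipes differ in how they hold it up. In Friday's flask the forward first exchange, at the charged c(starting complex), consumes the ligand on a time of 44.4 s, shorter than the run of 60 s, so I expected S there to sink early. In Sunday's flask the starting complex arrives on average 25.0 s after the start, so I expected that fall to come later. In Tuesday's flask the ligand starts from nothing, and so does S. I decided on Sunday's recipe, though by hand I could not place Friday's against Tuesday's.

The forecast, which went further and gave end shares, also chose Sunday's: 57.5% (55% to 60%) for Friday's, 67.5% (65% to 70%) for Sunday's and 61% (58% to 64%) for Tuesday's, on the ground that “Sunday keeps the ligand high”.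

The simulation gave Sunday's, with 58.0% for Friday's, 67.3% for Sunday's and 61.2% for Tuesday's, each inside its range.

At 1.00 min Sunday's flask held 55.5% of its ligand and 76.1% of its capture agent, so S stood at 2.70, against 2.30 in Friday's flask. At 0.613 min in Sunday's flask, the loss of complex with one exchanged to decomposed reagent ran 17 times its forward second exchange, and at the charged c(capture agent) the constant of that loss, 0.0710 s⁻¹, stands against 0.00145 s⁻¹ for capture, so S ranks two small branches beside a larger one. With 0.15 M of incoming ligand in Sunday's flask, S at the charges is 6.17, a share of 86.1%. The computed end share there was 78.4%.

The rate constants belong to no real substance; the run is a simulation.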